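**Plan**

1. Retrosynthesis: the hydroxyquinone (ring B) is taken back to a 2,4,5-trimethoxy-3-prenylphenyl group (oxidative demethylation, then hydrolysis of the vinylogous ester), and the O5 methyl / O7–H pair to a 5,7-bis(MOM) chroman.
2. The pyran ring (ring C) is then cut at C4–C4a and O1–C2, giving the symmetric 3,5-bis(methoxymethoxy)-4-prenylphenol and a 2-arylacrolein that supplies C2, C3 and C4; both aryl–prenyl bonds go back to aryllithiums and prenyl bromide.
3. Enabling feature: ring A is 1,3,5-trioxygenated and C4a lies ortho to the O1 phenol, so C4a can attack as a carbon nucleophile while O1 closes onto C2; C2, C3 and C4 map onto the carbonyl, α- and β-carbon of an acrolein carrying ring B.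
4. Forward: ring A (from phloroglucinol) and ring B (from 2,4,5-trimethoxybenzaldehyde) are each prenylated by directed ortho-lithiation and joined in step 10, where C4–C4a forms and ring C closes as a lactol. Reduction and Mitsunobu closure give the chroman; the O5/O7 distinction and the quinone come last.
5. Stereochemistry: C3 (R), the only stereocentre, is set in step 10 by catalyst-controlled protonation of an enamine; no later step makes or breaks a bond at C3.

Key step: step 10

Remarks. Isoflavan numbering is used (O1, C2, C3, C4, C4a–C8a; primed atoms for ring B). Prenyl = 3-methylbut-2-en-1-yl, MOM = methoxymethyl, TIPS = triisopropylsilyl. The target SMILES is read as 3R (C2 > C1′ > C4 > H).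
Assumption: the sense of induction of the diamine catalyst in step 10 cannot be assigned with certainty in advance; the (S)-diamine is written, and its mirror image, equally accessible, is used instead if that is the one leading to 3R.

**Route**

Step 1
Reactants: 1 phloroglucinol
Product: 2 5-[(triisopropylsilyl)oxy]benzene-1,3-diol
Conditions: iPr3SiCl (0.5 equiv), imidazole, DMF, 0 °C to rt
Reagents that add atoms: triisopropylsilyl chloride, CC(C)[Si](Cl)(C(C)C)C(C)C
Why: Silylation of one of three equivalent phenols with a bulky silyl chloride; keeping the cheap triol in excess should hold the reaction at the mono-ether.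

Step 2
Reactants: 2 5-[(triisopropylsilyl)oxy]benzene-1,3-diol
Product: 3 [3,5-bis(methoxymethoxy)phenoxy]triisopropylsilane
Conditions: MOMCl (3 equiv), iPr2NEt, CH2Cl2, 0 °C to rt
Reagents that add atoms: chloromethyl methyl ether, COCCl
Why: Williamson-type O-alkylation of both remaining phenols with an α-chloro ether under amine base, which leaves the aryl silyl ether untouched.

Step 3
Reactants: 3 [3,5-bis(methoxymethoxy)phenoxy]triisopropylsilane; 4 prenyl bromide (1-bromo-3-methylbut-2-ene)
Product: 6 [3,5-bis(methoxymethoxy)-4-prenylphenoxy]triisopropylsilane, via aryllithium 5 (not isolated)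
Conditions: n-BuLi, THF, 0 °C; then prenyl bromide, −78 °C to rt
Reagents that add atoms: none
Why: Directed ortho-metalation at the one carbon flanked by two coordinating MOM ethers (the sites next to the bulky, non-coordinating silyl ether should stay untouched), followed by SN2 alkylation of the aryllithium at the primary carbon of the allylic bromide.

Step 4
Reactants: 6 [3,5-bis(methoxymethoxy)-4-prenylphenoxy]triisopropylsilane
Product: 7 3,5-bis(methoxymethoxy)-4-prenylphenol
Conditions: Bu4NF, AcOH, THF, 0 °C
Reagents that add atoms: none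
Why: Fluoride-induced cleavage of the aryl Si–O bond; the acetic acid buffer avoids a free phenoxide, and MOM ethers and the alkene are inert.

Step 5
Reactants: 8 2,4,5-trimethoxybenzaldehyde
Product: 9 1,2,4-trimethoxy-5-(2-methoxyethenyl)benzene (E/Z mixture)
Conditions: Ph3P(CH2OMe)Cl, KOtBu, THF, 0 °C to rt
Reagents that add atoms: (methoxymethyl)triphenylphosphonium chloride, COC[P+](c1ccccc1)(c1ccccc1)c1ccccc1.[Cl-]
Why: Wittig methoxymethylenation of an aromatic aldehyde gives the one-carbon-homologated enol ether; its geometry is of no consequence.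

Step 6
Reactants: 9 1,2,4-trimethoxy-5-(2-methoxyethenyl)benzene
Product: 10 1-(2,2-dimethoxyethyl)-2,4,5-trimethoxybenzene
Conditions: MeOH, p-TsOH·H2O (cat.), rt
Reagents that add atoms: methanol, CO
Why: Acid-catalysed addition of methanol to the enol ether (protonation at the benzylic carbon, capture of the oxocarbenium ion) gives the dimethyl acetal, which masks the aldehyde for the organolithium step.

Step 7
Reactants: 10 1-(2,2-dimethoxyethyl)-2,4,5-trimethoxybenzene; 4 prenyl bromide
Product: 12 1-(2,2-dimethoxyethyl)-2,4,5-trimethoxy-3-prenylbenzene, via aryllithium 11 (not isolated)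
Conditions: n-BuLi, TMEDA, THF, 0 °C; then prenyl bromide, −78 °C to rt
Reagents that add atoms: none
Why: Directed ortho-metalation at C3′, the only ring C–H lying between two methoxy groups, then SN2 alkylation with the allylic bromide; the acetal is inert to the base.

Step 8
Reactants: 12 1-(2,2-dimethoxyethyl)-2,4,5-trimethoxy-3-prenylbenzene
Product: 13 2-(2,4,5-trimethoxy-3-prenylphenyl)acetaldehyde
Conditions: 1 M HCl (aq), THF, rt; used crude
Reagents that add atoms: water, O
Why: Acetal hydrolysis in dilute acid, mild enough to spare the trisubstituted alkene; the self-condensing arylacetaldehyde is carried on without purification.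

Step 9
Reactants: 13 2-(2,4,5-trimethoxy-3-prenylphenyl)acetaldehyde
Product: 15 2-(2,4,5-trimethoxy-3-prenylphenyl)prop-2-enal, via Mannich base 14 (not isolated)
Conditions: [Me2N=CH2]I, Et3N, CH2Cl2, rt; used at once
Reagents that add atoms: dimethyl(methylidene)ammonium iodide, C=[N+](C)C.[I-]
Why: Mannich reaction at the enolisable benzylic α-carbon, then E1cB loss of dimethylamine from the β-amino aldehyde, gives the α-methylene aldehyde.

Step 10
Reactants: 7 3,5-bis(methoxymethoxy)-4-prenylphenol; 15 2-(2,4,5-trimethoxy-3-prenylphenyl)prop-2-enal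
Product: 17 (3R)-5,7-bis(methoxymethoxy)-6-prenyl-3-(2,4,5-trimethoxy-3-prenylphenyl)chroman-2-ol (both C2 anomers), via open-chain hydroxy aldehyde 16 (not isolated)
Conditions: (S)-N1,N1-diethyl-3,3-dimethylbutane-1,2-diamine (20 mol %), CF3SO3H (20 mol %), 7 (1.5 equiv), CHCl3, 0 °C
Reagents that add atoms: none
Why: Proposed new method: the primary amine of the catalyst condenses with enal 15 to an iminium ion, whose unsubstituted β-carbon is attacked by phenol 7 through the ring carbon ortho to the free hydroxyl (C4–C4a), and rearomatisation leaves an enamine bearing ring B on its α-carbon. The protonated tertiary amine of the same catalyst, held next to that carbon, passes its proton to one face of the enamine and so sets C3 (R); hydrolysis then releases aldehyde 16 and the catalyst. The O1 phenol adds to the aldehyde carbon in a 6-exo-trig closure (O1–C2) to give lactol 17, which keeps the α-aryl aldehyde from re-forming an enamine and so guards C3. The closest known reactions are the amine-catalysed Friedel–Crafts addition of electron-rich phenols to enals with hemiacetal closure and the primary-amine-catalysed conjugate addition to α-substituted acroleins with enantioselective enamine protonation; their union on a 2-arylacrolein is the untested part. Regioselectivity needs no control, because the two carbons ortho to the hydroxyl of 7 are equivalent by symmetry, the para carbon carries the prenyl group and the MOM ethers leave O1 as the only oxygen able to close; the excess of 7 should hold back a second alkylation at C8, and enantioselectivity rests on the catalyst alone.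

Step 11
Reactants: 17 (3R)-5,7-bis(methoxymethoxy)-6-prenyl-3-(2,4,5-trimethoxy-3-prenylphenyl)chroman-2-ol
Product: 18 (2R)-3-[6-hydroxy-2,4-bis(methoxymethoxy)-3-prenylphenyl]-2-(2,4,5-trimethoxy-3-prenylphenyl)propan-1-ol
Conditions: NaBH4, THF/MeOH, −20 to 0 °C (on crude 17)
Reagents that add atoms: none
Why: Borohydride reduces the hydroxy aldehyde in equilibrium with the lactol to the primary alcohol; the low temperature should let reduction outrun enolisation, and C3 is then no longer α to a carbonyl.

Step 12
Reactants: 18 (2R)-3-[6-hydroxy-2,4-bis(methoxymethoxy)-3-prenylphenyl]-2-(2,4,5-trimethoxy-3-prenylphenyl)propan-1-ol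
Product: 19 (3R)-5,7-bis(methoxymethoxy)-6-prenyl-3-(2,4,5-trimethoxy-3-prenylphenyl)chroman
Conditions: PPh3, DIAD, THF, 0 °C to rt
Reagents that add atoms: none
Why: Intramolecular Mitsunobu etherification, in which the O1 phenol displaces the activated primary alcohol (6-exo-tet) and closes O1–C2 without touching C3.

Step 13
Reactants: 19 (3R)-5,7-bis(methoxymethoxy)-6-prenyl-3-(2,4,5-trimethoxy-3-prenylphenyl)chroman
Product: 20 (3R)-6-prenyl-3-(2,4,5-trimethoxy-3-prenylphenyl)chroman-5,7-diol
Conditions: HCl (1.25 M in MeOH), 0 °C to rt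
Reagents that add atoms: none
Why: Acid-catalysed acetal exchange passes both MOM groups to methanol; dilute acid at or below room temperature is the usual way to do this next to prenyl groups without cyclising them onto the freed phenols.

Step 14
Reactants: 20 (3R)-6-prenyl-3-(2,4,5-trimethoxy-3-prenylphenyl)chroman-5,7-diol
Product: 21 (3R)-6-prenyl-7-[(triisopropylsilyl)oxy]-3-(2,4,5-trimethoxy-3-prenylphenyl)chroman-5-ol
Conditions: iPr3SiCl (1.05 equiv), imidazole, CH2Cl2, 0 °C
Reagents that add atoms: triisopropylsilyl chloride, CC(C)[Si](Cl)(C(C)C)C(C)C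
Why: Site-selective silylation on steric grounds: O7 has one ortho substituent (prenyl; H at C8), whereas O5 is flanked by the prenyl group and the C4 methylene and should resist the bulky chloride.

Step 15
Reactants: 21 (3R)-6-prenyl-7-[(triisopropylsilyl)oxy]-3-(2,4,5-trimethoxy-3-prenylphenyl)chroman-5-ol
Product: 22 (3R)-5-methoxy-6-prenyl-7-[(triisopropylsilyl)oxy]-3-(2,4,5-trimethoxy-3-prenylphenyl)chroman
Conditions: MeI, K2CO3, acetone, 50 °C
Reagents that add atoms: iodomethane, CI
Why: Williamson methylation of the one remaining phenol; the aryl TIPS ether should tolerate anhydrous carbonate.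

Step 16
Reactants: 22 (3R)-5-methoxy-6-prenyl-7-[(triisopropylsilyl)oxy]-3-(2,4,5-trimethoxy-3-prenylphenyl)chroman
Product: 23 2-methoxy-3-prenyl-5-[(3R)-5-methoxy-6-prenyl-7-(triisopropylsilyloxy)chroman-3-yl]-1,4-benzoquinone
Conditions: (NH4)2Ce(NO3)6 (2.5 equiv), MeCN/H2O, 0 °C, short reaction time
Reagents that add atoms: water, O
Why: Oxidative demethylation of the para-dimethoxy pair (C2′/C5′) by tetravalent cerium gives the p-quinone; the 1,2,4-trioxygenated ring B should be oxidised well before the meta-oxygenated ring A, and the C4′ methoxy stays as a vinylogous ester.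

Step 17
Reactants: 23 2-methoxy-3-prenyl-5-[(3R)-5-methoxy-6-prenyl-7-(triisopropylsilyloxy)chroman-3-yl]-1,4-benzoquinone
Product: 24 2-hydroxy-3-prenyl-5-[(3R)-5-methoxy-6-prenyl-7-(triisopropylsilyloxy)chroman-3-yl]-1,4-benzoquinone
Conditions: NaOH (0.5 M aq), THF, 0 °C, argon; then cold 1 M HCl to pH 3
Reagents that add atoms: sodium hydroxide, [Na+].[OH-]
Why: Addition–elimination of hydroxide at the methoxy-bearing carbon of the vinylogous ester gives the hydroxyquinone, whose delocalised anion resists further attack; any early loss of the silyl group converges on the target in the next step.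

Step 18
Reactants: 24 2-hydroxy-3-prenyl-5-[(3R)-5-methoxy-6-prenyl-7-(triisopropylsilyloxy)chroman-3-yl]-1,4-benzoquinone
Product: 25 2-hydroxy-5-[(3R)-7-hydroxy-5-methoxy-6-prenylchroman-3-yl]-3-prenyl-1,4-benzoquinone (CNP0148998.1)
Conditions: Bu4NF, AcOH, THF, 0 °C
Reagents that add atoms: none
Why: Buffered fluoride cleavage of the aryl silyl ether frees O7–H without exposing the quinone, the prenyl groups or C3 to strong base or acid.

**Compound list**

1 | phloroglucinol | Oc1cc(O)cc(O)c1 | starting material
2 | 5-[(triisopropylsilyl)oxy]benzene-1,3-diol | CC(C)[Si](Oc1cc(O)cc(O)c1)(C(C)C)C(C)C | intermediate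
3 | [3,5-bis(methoxymethoxy)phenoxy]triisopropylsilane | COCOc1cc(OCOC)cc(O[Si](C(C)C)(C(C)C)C(C)C)c1 | intermediate
4 | prenyl bromide | CC(C)=CCBr | starting material
5 | [2,6-bis(methoxymethoxy)-4-(triisopropylsilyloxy)phenyl]lithium | [Li]c1c(OCOC)cc(O[Si](C(C)C)(C(C)C)C(C)C)cc1OCOC | intermediate
6 | [3,5-bis(methoxymethoxy)-4-prenylphenoxy]triisopropylsilane | COCOc1cc(O[Si](C(C)C)(C(C)C)C(C)C)cc(OCOC)c1CC=C(C)C | intermediate
7 | 3,5-bis(methoxymethoxy)-4-prenylphenol | COCOc1cc(O)cc(OCOC)c1CC=C(C)C | intermediate
8 | 2,4,5-trimethoxybenzaldehyde | COc1cc(OC)c(C=O)cc1OC | starting material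
9 | 1,2,4-trimethoxy-5-(2-methoxyethenyl)benzene (E/Z) | COC=Cc1cc(OC)c(OC)cc1OC | intermediate
10 | 1-(2,2-dimethoxyethyl)-2,4,5-trimethoxybenzene | COC(OC)Cc1cc(OC)c(OC)cc1OC | intermediate
11 | [3-(2,2-dimethoxyethyl)-2,5,6-trimethoxyphenyl]lithium | COC(OC)Cc1cc(OC)c(OC)c([Li])c1OC | intermediate
12 | 1-(2,2-dimethoxyethyl)-2,4,5-trimethoxy-3-prenylbenzene | COC(OC)Cc1cc(OC)c(OC)c(CC=C(C)C)c1OC | intermediate
13 | 2-(2,4,5-trimethoxy-3-prenylphenyl)acetaldehyde | O=CCc1cc(OC)c(OC)c(CC=C(C)C)c1OC | intermediate
14 | 3-(dimethylamino)-2-(2,4,5-trimethoxy-3-prenylphenyl)propanal (racemic) | CN(C)CC(C=O)c1cc(OC)c(OC)c(CC=C(C)C)c1OC | intermediate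
15 | 2-(2,4,5-trimethoxy-3-prenylphenyl)prop-2-enal | C=C(C=O)c1cc(OC)c(OC)c(CC=C(C)C)c1OC | intermediate
16 | (2R)-3-[6-hydroxy-2,4-bis(methoxymethoxy)-3-prenylphenyl]-2-(2,4,5-trimethoxy-3-prenylphenyl)propanal | COCOc1c(CC=C(C)C)c(OCOC)cc(O)c1C[C@H](c1cc(OC)c(OC)c(CC=C(C)C)c1OC)C=O | intermediate
17 | (3R)-5,7-bis(methoxymethoxy)-6-prenyl-3-(2,4,5-trimethoxy-3-prenylphenyl)chroman-2-ol (C2 anomers) | COCOc1c(CC=C(C)C)c(OCOC)cc2c1C[C@H](c1cc(OC)c(OC)c(CC=C(C)C)c1OC)C(O)O2 | intermediate
18 | (2R)-3-[6-hydroxy-2,4-bis(methoxymethoxy)-3-prenylphenyl]-2-(2,4,5-trimethoxy-3-prenylphenyl)propan-1-ol | COCOc1c(CC=C(C)C)c(OCOC)cc(O)c1C[C@H](c1cc(OC)c(OC)c(CC=C(C)C)c1OC)CO | intermediate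
19 | (3R)-5,7-bis(methoxymethoxy)-6-prenyl-3-(2,4,5-trimethoxy-3-prenylphenyl)chroman | COCOc1c(CC=C(C)C)c(OCOC)cc2c1C[C@H](c1cc(OC)c(OC)c(CC=C(C)C)c1OC)CO2 | intermediate
20 | (3R)-6-prenyl-3-(2,4,5-trimethoxy-3-prenylphenyl)chroman-5,7-diol | Oc1c(CC=C(C)C)c(O)cc2c1C[C@H](c1cc(OC)c(OC)c(CC=C(C)C)c1OC)CO2 | intermediate
21 | (3R)-6-prenyl-7-[(triisopropylsilyl)oxy]-3-(2,4,5-trimethoxy-3-prenylphenyl)chroman-5-ol | Oc1c(CC=C(C)C)c(O[Si](C(C)C)(C(C)C)C(C)C)cc2c1C[C@H](c1cc(OC)c(OC)c(CC=C(C)C)c1OC)CO2 | intermediate
22 | (3R)-5-methoxy-6-prenyl-7-[(triisopropylsilyl)oxy]-3-(2,4,5-trimethoxy-3-prenylphenyl)chroman | COc1c(CC=C(C)C)c(O[Si](C(C)C)(C(C)C)C(C)C)cc2c1C[C@H](c1cc(OC)c(OC)c(CC=C(C)C)c1OC)CO2 | intermediate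
23 | 2-methoxy-3-prenyl-5-[(3R)-5-methoxy-6-prenyl-7-(triisopropylsilyloxy)chroman-3-yl]-1,4-benzoquinone | COc1c(CC=C(C)C)c(O[Si](C(C)C)(C(C)C)C(C)C)cc2c1C[C@H](C1=CC(=O)C(OC)=C(CC=C(C)C)C1=O)CO2 | intermediate
24 | 2-hydroxy-3-prenyl-5-[(3R)-5-methoxy-6-prenyl-7-(triisopropylsilyloxy)chroman-3-yl]-1,4-benzoquinone | COc1c(CC=C(C)C)c(O[Si](C(C)C)(C(C)C)C(C)C)cc2c1C[C@H](C1=CC(=O)C(O)=C(CC=C(C)C)C1=O)CO2 | intermediate
25 | 2-hydroxy-5-[(3R)-7-hydroxy-5-methoxy-6-prenylchroman-3-yl]-3-prenyl-1,4-benzoquinone | COc1c(CC=C(C)C)c(O)cc2c1C[C@H](C1=CC(=O)C(O)=C(CC=C(C)C)C1=O)CO2 | target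

**Step count**

Total: 18 steps. Longest linear sequence: 14 steps (steps 5–18, from 2,4,5-trimethoxybenzaldehyde); the ring A branch (steps 1–4) joins at step 10.

**Steps most likely to fail**

Step 10 (new method). What may go wrong: weak face discrimination in the proton transfer to the α-aryl enamine, loss of configuration through renewed enamine formation from the open aldehyde before it closes, and a second alkylation at C8. The fallback keeps the bond formation but frees it of any stereochemical task and sets C3 in the reduction instead. It sets out from 7 and 15, which are combined under an achiral primary ammonium salt (cyclohexylamine, CF3CO2H, CHCl3, rt). Iminium-type Friedel–Crafts addition of electron-rich phenols to enals with hemiacetal closure is an established reaction class. This should give the racemic lactol 5,7-bis(methoxymethoxy)-6-prenyl-3-(2,4,5-trimethoxy-3-prenylphenyl)chroman-2-ol F1. F1 is then hydrogenated under dynamic kinetic resolution: H2 (50 bar), RuCl2(SDP)(DACH) (SDP = 7,7′-bis(diphenylphosphino)-1,1′-spirobiindane, DACH = trans-1,2-diaminocyclohexane; matched ligand pair, with the enantiomer of the complex chosen for the R product), KOtBu (more than one equivalent, since the phenol takes up one), iPrOH, rt. The base opens the lactol and racemises the α-aryl aldehyde through its enolate faster than it is reduced, and the chiral ruthenium hydride reduces one aldehyde enantiomer preferentially. This class of carbonyl-selective catalyst leaves isolated trisubstituted alkenes alone, and asymmetric hydrogenation of racemic α-aryl aldehydes in this way is known chemistry. The product is diol 18, where the fallback rejoins the route ahead of step 12.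

Step 14. What may go wrong: incomplete discrimination between O7 and O5 during silylation, giving some O5 silylation or double silylation. The fallback replaces selective protection by selective deprotection. It sets out from 20, which is peracetylated (Ac2O, pyridine, DMAP cat., CH2Cl2) to the diacetate (3R)-6-prenyl-3-(2,4,5-trimethoxy-3-prenylphenyl)chroman-5,7-diyl diacetate F2. Enzymatic alcoholysis (Candida antarctica lipase B, n-BuOH, tert-butyl methyl ether, 40 °C) should remove only the exposed 7-acetate, the 5-acetate being shielded on both sides, to give (3R)-7-hydroxy-6-prenyl-3-(2,4,5-trimethoxy-3-prenylphenyl)chroman-5-yl acetate F3. The single free phenol is silylated (iPr3SiCl, imidazole, CH2Cl2) to (3R)-6-prenyl-7-[(triisopropylsilyl)oxy]-3-(2,4,5-trimethoxy-3-prenylphenyl)chroman-5-yl acetate F4. Reductive removal of the acetate (iBu2AlH, CH2Cl2, −78 °C) then returns to the route at 21.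

Step 16. What may go wrong: over-oxidation (ring A or the alkenes), competing ortho-quinone formation across C4′/C5′, or loss of the silyl ether in the acidic cerium medium. The fallback replaces the one-electron chemical oxidant by anodic oxidation in buffered methanol. It sets out from 22, which is electrolysed (graphite anode, LiClO4, 2,6-lutidine, MeOH, 0 °C, constant current, undivided cell). Anodic bis-methoxylation of para-dimethoxyarenes is known and should give the quinone bis(dimethyl acetal) (3R)-5-methoxy-3-[3,3,4,6,6-pentamethoxy-5-prenylcyclohexa-1,4-dien-1-yl]-6-prenyl-7-[(triisopropylsilyl)oxy]chroman F5. Mild hydrolysis of both acetals (AcOH/H2O/THF, rt) then returns to the route at 23.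

**Further compounds**

F1 | step 10 | 5,7-bis(methoxymethoxy)-6-prenyl-3-(2,4,5-trimethoxy-3-prenylphenyl)chroman-2-ol, racemic at C3 | COCOc1c(CC=C(C)C)c(OCOC)cc2c1CC(c1cc(OC)c(OC)c(CC=C(C)C)c1OC)C(O)O2
F2 | step 14 | (3R)-6-prenyl-3-(2,4,5-trimethoxy-3-prenylphenyl)chroman-5,7-diyl diacetate | CC(=O)Oc1c(CC=C(C)C)c(OC(C)=O)cc2c1C[C@H](c1cc(OC)c(OC)c(CC=C(C)C)c1OC)CO2
F3 | step 14 | (3R)-7-hydroxy-6-prenyl-3-(2,4,5-trimethoxy-3-prenylphenyl)chroman-5-yl acetate | CC(=O)Oc1c(CC=C(C)C)c(O)cc2c1C[C@H](c1cc(OC)c(OC)c(CC=C(C)C)c1OC)CO2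
F4 | step 14 | (3R)-6-prenyl-7-[(triisopropylsilyl)oxy]-3-(2,4,5-trimethoxy-3-prenylphenyl)chroman-5-yl acetate | CC(=O)Oc1c(CC=C(C)C)c(O[Si](C(C)C)(C(C)C)C(C)C)cc2c1C[C@H](c1cc(OC)c(OC)c(CC=C(C)C)c1OC)CO2
F5 | step 16 | (3R)-5-methoxy-3-[3,3,4,6,6-pentamethoxy-5-prenylcyclohexa-1,4-dien-1-yl]-6-prenyl-7-[(triisopropylsilyl)oxy]chroman | COc1c(CC=C(C)C)c(O[Si](C(C)C)(C(C)C)C(C)C)cc2c1C[C@H](C1=CC(OC)(OC)C(OC)=C(CC=C(C)C)C1(OC)OC)CO2
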